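**Retrosynthetic overview**

1. Target 16 is a 19-membered ring made of ring A (methoxy arene, 1,3-linked), ring B (1,4-phenylene), ring C (phenol, 1,3-linked) and ring D (1,3-phenylene), joined by two diaryl ether oxygens (A–O–B, C–O–D) and two CH2CH2 bridges (B–C, D–A).
2. The last disconnection is the CH2–CH2 bond of the D–A bridge: 16 comes from macrocyclic stilbene 15, made by McMurry macrocyclisation of open-chain dialdehyde 13; one hydrogenation then saturates the new C=C and frees the phenol.
3. Enabling feature: both bridge carbons are unsubstituted benzylic carbons, one on ring A (para to OMe) and one on ring D (meta to the ether O), so each can be carried as an aryl nitrile, released as ArCHO and joined reductively; the 1,3-linkages of rings A, C and D fold the chain D–O–C–CH2CH2–B–O–A into a loop.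
4. Open chain: B–C bridge by Wittig olefination (8 + 3) and chemoselective hydrogenation; A–O–B ether by SNAr (1 + 2); C–O–D ether by Ullmann coupling (4 + 5).
5. Ring order: the four benzene rings are bought; the macrocycle is the only ring formed, in step 8.

Key step: step 8

Assumption: olefins 10 and 15 are expected as E/Z mixtures and intermediate 14 as a diastereomer mixture, so their SMILES leave this geometry open because all isomers converge on hydrogenation or deoxygenation; 14 is drawn as its simplest dichlorotitanium diolate.

**Route**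

Step 1
Reactants: 1 3-hydroxy-4-methoxybenzonitrile; 2 4-fluorobenzaldehyde
Product: 3 3-(4-formylphenoxy)-4-methoxybenzonitrile
Conditions: K2CO3 (2 equiv), DMF, 130 °C
Reagents that add atoms: none
Why: Nucleophilic aromatic substitution (SNAr) in which the phenoxide of 1 displaces the fluoride para to the activating formyl group of 2, the nitrile being inert to carbonate.

Step 2
Reactants: 4 4-(benzyloxy)-3-hydroxybenzaldehyde; 5 3-iodobenzonitrile
Product: 6 3-[2-(benzyloxy)-5-formylphenoxy]benzonitrile
Conditions: CuI (10 mol%), N,N-dimethylglycine hydrochloride (30 mol%), Cs2CO3 (2 equiv), 1,4-dioxane, 90 °C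
Reagents that add atoms: none
Why: Ullmann-type copper-catalysed diaryl ether synthesis with an amino acid ligand should couple the phenoxide of 4 with aryl iodide 5, and aldehyde, nitrile and benzyl ether tolerate these conditions.

Step 3
Reactants: 6 3-[2-(benzyloxy)-5-formylphenoxy]benzonitrile
Product: 7 3-[2-(benzyloxy)-5-(hydroxymethyl)phenoxy]benzonitrile
Conditions: NaBH4, MeOH/THF, 0 °C
Reagents that add atoms: none
Why: Borohydride reduction of an aryl aldehyde to the benzylic alcohol, which leaves the aryl nitrile and the ethers untouched at 0 °C.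

Step 4
Reactants: 7 3-[2-(benzyloxy)-5-(hydroxymethyl)phenoxy]benzonitrile
Product: 8 {[4-(benzyloxy)-3-(3-cyanophenoxy)phenyl]methyl}triphenylphosphonium bromide
Conditions: PPh3·HBr, MeCN, reflux
Reagents that add atoms: triphenylphosphine hydrobromide, [Br-].[PH+](c1ccccc1)(c1ccccc1)c1ccccc1
Why: Acid-promoted substitution of the activated para-alkoxybenzylic hydroxyl by triphenylphosphine should give the benzylic phosphonium salt directly from the alcohol (phosphonium salt formation with PPh3·HBr).

Step 5
Reactants: 8 {[4-(benzyloxy)-3-(3-cyanophenoxy)phenyl]methyl}triphenylphosphonium bromide; 3 3-(4-formylphenoxy)-4-methoxybenzonitrile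
Product: 10 3-{4-[2-[4-(benzyloxy)-3-(3-cyanophenoxy)phenyl]ethenyl]phenoxy}-4-methoxybenzonitrile (E/Z mixture), via phosphonium ylide 9 (not isolated)
Conditions: K2CO3, 18-crown-6 (cat.), CH2Cl2, reflux
Reagents that add atoms: none
Why: Wittig olefination of aryl aldehyde 3 with the semi-stabilised benzylic ylide 9 under solid–liquid phase-transfer conditions that both nitriles tolerate; the alkene geometry is irrelevant because step 6 saturates it.

Step 6
Reactants: 10 3-{4-[2-[4-(benzyloxy)-3-(3-cyanophenoxy)phenyl]ethenyl]phenoxy}-4-methoxybenzonitrile (E/Z mixture)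
Product: 11 3-{4-[2-[4-(benzyloxy)-3-(3-cyanophenoxy)phenyl]ethyl]phenoxy}-4-methoxybenzonitrile
Conditions: H2 (1 atm), 5% Pd/C, Ph2S (cat.), EtOAc, rt
Reagents that add atoms: none
Why: Chemoselective heterogeneous catalytic hydrogenation, in which sulfide-poisoned Pd/C should saturate the stilbene C=C while hydrogenolysis of the aryl benzyl ether and reduction of the nitriles are suppressed.

Step 7
Reactants: 11 3-{4-[2-[4-(benzyloxy)-3-(3-cyanophenoxy)phenyl]ethyl]phenoxy}-4-methoxybenzonitrile
Product: 13 3-{4-[2-[4-(benzyloxy)-3-(3-formylphenoxy)phenyl]ethyl]phenoxy}-4-methoxybenzaldehyde, via bis(aluminium aldimine) 12 (not isolated)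
Conditions: DIBAL-H (3 equiv), CH2Cl2, –78 to 0 °C; then 1 M aq. HCl, rt
Reagents that add atoms: water, O
Why: DIBAL-H partial reduction of aryl nitriles stops at the N-aluminated aldimine 12 at low temperature and aqueous acid hydrolyses it to the aldehyde, so both chain termini are unmasked in one operation while the ethers are inert.

Step 8
Reactants: 13 3-{4-[2-[4-(benzyloxy)-3-(3-formylphenoxy)phenyl]ethyl]phenoxy}-4-methoxybenzaldehyde
Product: 15 O-benzyl macrocyclic stilbene (19-membered ring; CH=CH linking ring D to ring A; E/Z mixture), via titanium pinacolate 14 (not isolated)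
Conditions: TiCl4, Zn, pyridine, THF, reflux; 13 added by syringe pump (high dilution)
Reagents that add atoms: none
Why: Low-valent titanium generated from TiCl4 and Zn reduces both formyl groups of 13 by single-electron transfer, carbon–carbon coupling at the metal gives the titanium pinacolate 14, and at reflux both C–O bonds are cleaved with transfer of the oxygens to titanium, which leaves a C=C bond between the two former formyl carbons (McMurry coupling). The closest known reaction type is the intramolecular McMurry coupling of aromatic dialdehydes to macrocyclic stilbenes, a closure in use for stilbenophanes and macrocyclic bis(bibenzyl) ethers. One ring is closed, the 19-membered macrocycle, by end-to-end coupling of the two chain termini (the formyl carbon on ring A with the formyl carbon on ring D). No stereocentre remains, because the two carbinol centres of 14 are erased on deoxygenation and either alkene geometry is saturated in step 9. The step needs ring closure to win over intermolecular coupling and deoxygenation to go to completion; the first is secured by slow addition that keeps free 13 very dilute and by the fold that the 1,3-linkages of rings A, C and D and the two diaryl ether bends impose on the chain, the second by prolonged reflux in THF with pyridine. Only the two aryl aldehydes are reducible under these conditions, since the diaryl ethers and the methyl ether are inert, and any loss of the benzyl group would still lead to 16 after step 9.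

Step 9
Reactants: 15 O-benzyl macrocyclic stilbene (E/Z mixture)
Product: 16 target macrocycle (free phenol on ring C; CH2CH2 bridges B–C and D–A; OMe on ring A)
Conditions: H2 (1 atm), 10% Pd/C, EtOAc/MeOH, rt
Reagents that add atoms: none
Why: Heterogeneous catalytic hydrogenation over unpoisoned Pd/C should saturate the macrocyclic stilbene and hydrogenolyse the aryl benzyl ether in the same operation, while the methyl ether, the diaryl ethers and the arenes are inert at 1 atm and rt.

**Compound list**

1 | 3-hydroxy-4-methoxybenzonitrile | COc1ccc(C#N)cc1O | starting material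
2 | 4-fluorobenzaldehyde | O=Cc1ccc(F)cc1 | starting material
3 | 3-(4-formylphenoxy)-4-methoxybenzonitrile | COc1ccc(C#N)cc1Oc1ccc(C=O)cc1 | intermediate
4 | 4-(benzyloxy)-3-hydroxybenzaldehyde | O=Cc1ccc(OCc2ccccc2)c(O)c1 | starting material
5 | 3-iodobenzonitrile | N#Cc1cccc(I)c1 | starting material
6 | 3-[2-(benzyloxy)-5-formylphenoxy]benzonitrile | O=Cc1ccc(OCc2ccccc2)c(Oc2cccc(C#N)c2)c1 | intermediate
7 | 3-[2-(benzyloxy)-5-(hydroxymethyl)phenoxy]benzonitrile | OCc1ccc(OCc2ccccc2)c(Oc2cccc(C#N)c2)c1 | intermediate
8 | {[4-(benzyloxy)-3-(3-cyanophenoxy)phenyl]methyl}triphenylphosphonium bromide | [Br-].N#Cc1cccc(Oc2cc(C[P+](c3ccccc3)(c3ccccc3)c3ccccc3)ccc2OCc2ccccc2)c1 | intermediate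
9 | [4-(benzyloxy)-3-(3-cyanophenoxy)benzylidene]triphenylphosphorane (ylide; formed in the flask, not isolated) | N#Cc1cccc(Oc2cc(C=P(c3ccccc3)(c3ccccc3)c3ccccc3)ccc2OCc2ccccc2)c1 | intermediate
10 | 3-{4-[2-[4-(benzyloxy)-3-(3-cyanophenoxy)phenyl]ethenyl]phenoxy}-4-methoxybenzonitrile (E/Z mixture, geometry left open) | COc1ccc(C#N)cc1Oc1ccc(C=Cc2ccc(OCc3ccccc3)c(Oc3cccc(C#N)c3)c2)cc1 | intermediate
11 | 3-{4-[2-[4-(benzyloxy)-3-(3-cyanophenoxy)phenyl]ethyl]phenoxy}-4-methoxybenzonitrile | COc1ccc(C#N)cc1Oc1ccc(CCc2ccc(OCc3ccccc3)c(Oc3cccc(C#N)c3)c2)cc1 | intermediate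
12 | bis(N-diisobutylaluminium aldimine) of 13 (both nitriles reduced to CH=N–Al(iBu)2; formed in the flask, not isolated) | COc1ccc(C=N[Al](CC(C)C)CC(C)C)cc1Oc1ccc(CCc2ccc(OCc3ccccc3)c(Oc3cccc(C=N[Al](CC(C)C)CC(C)C)c3)c2)cc1 | intermediate
13 | 3-{4-[2-[4-(benzyloxy)-3-(3-formylphenoxy)phenyl]ethyl]phenoxy}-4-methoxybenzaldehyde | COc1ccc(C=O)cc1Oc1ccc(CCc2ccc(OCc3ccccc3)c(Oc3cccc(C=O)c3)c2)cc1 | intermediate
14 | macrocyclic titanium pinacolate (19-membered ring closed; vicinal diolate on the D–A bridge; diastereomer mixture; formed in the flask, not isolated) | COc1ccc2cc1Oc1ccc(cc1)CCc1ccc(OCc3ccccc3)c(c1)Oc1cccc(c1)C1O[Ti](Cl)(Cl)OC12 | intermediate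
15 | O-benzyl macrocyclic stilbene (19-membered ring; CH=CH between rings D and A; E/Z mixture, geometry left open) | COc1ccc2cc1Oc1ccc(cc1)CCc1ccc(OCc3ccccc3)c(c1)Oc1cccc(c1)C=C2 | intermediate
16 | target macrocycle: ring A (OMe; ether O ortho to OMe; CH2 para to OMe) –O– ring B (1,4-phenylene) –CH2CH2– ring C (OH para to CH2; ether O ortho to OH) –O– ring D (1,3-phenylene) –CH2CH2– ring A | COc1ccc2cc1Oc1ccc(cc1)CCc1ccc(O)c(c1)Oc1cccc(c1)CC2 | target

**Summary**

Total step count: 9.
Longest linear sequence: 8 steps (steps 2 to 9, from 4 and 5).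

Steps most likely to fail:

1. Step 8. Intermolecular carbonyl coupling (oligomer formation) may outrun ring closure, or the coupling may stop at the pinacol stage without deoxygenation. Fallback: the ring would be closed at the sp3 level by an intramolecular Wurtz-type coupling, a closure with close precedent for macrocyclic bis(bibenzyl) ethers. It sets out from 13. Reduction with NaBH4 (MeOH/THF, 0 °C) should give the bis(hydroxymethyl) compound F1, and PBr3 (CH2Cl2, 0 °C) the bis(bromomethyl) compound F2. Slow addition of F2 to sodium and tetraphenylethene in THF (–78 °C to rt, high dilution) should give the saturated O-benzyl macrocycle F3. Hydrogenolysis of F3 (H2, Pd/C, EtOAc/MeOH) comes back to the route at 16.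

2. Step 2. The C–O bond formation may be sluggish at the phenoxide flanked by the benzyloxy group, with reductive loss of iodide from 5 and degradation of the aldehyde on prolonged heating with base. Fallback: the ether bond would be formed oxidatively from an arylboronic acid instead of by halide substitution (Chan–Lam coupling). It sets out from 4, which is coupled with (3-cyanophenyl)boronic acid (Cu(OAc)2, pyridine, 4 Å molecular sieves, CH2Cl2, air, rt) without strong base or heat. It comes back to the route at 6; no new compound is made on the way (F0).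

3. Step 6. Hydrogenolysis of the aryl benzyl ether may accompany saturation of the alkene. Fallback: the loss of the protecting group is accepted and repaired. It sets out from 10, which is hydrogenated exhaustively (H2, 10% Pd/C, EtOAc/MeOH, rt) to the free phenol F4 with the bibenzyl bridge saturated. Re-benzylation (BnBr, K2CO3, DMF, rt) comes back to the route at 11.

**Further compounds**

F1 | step 8 | [3-(4-{2-[4-(benzyloxy)-3-[3-(hydroxymethyl)phenoxy]phenyl]ethyl}phenoxy)-4-methoxyphenyl]methanol | COc1ccc(CO)cc1Oc1ccc(CCc2ccc(OCc3ccccc3)c(Oc3cccc(CO)c3)c2)cc1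
F2 | step 8 | 1-(benzyloxy)-2-[3-(bromomethyl)phenoxy]-4-(2-{4-[5-(bromomethyl)-2-methoxyphenoxy]phenyl}ethyl)benzene | COc1ccc(CBr)cc1Oc1ccc(CCc2ccc(OCc3ccccc3)c(Oc3cccc(CBr)c3)c2)cc1
F3 | step 8 | O-benzyl ether of 16 (saturated 19-membered macrocycle) | COc1ccc2cc1Oc1ccc(cc1)CCc1ccc(OCc3ccccc3)c(c1)Oc1cccc(c1)CC2
F0 | step 2 | none | none
F4 | step 6 | 3-{4-[2-[3-(3-cyanophenoxy)-4-hydroxyphenyl]ethyl]phenoxy}-4-methoxybenzonitrile | COc1ccc(C#N)cc1Oc1ccc(CCc2ccc(O)c(Oc3cccc(C#N)c3)c2)cc1
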